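## Structural features

- The target 18 is a benzophenone: two benzene rings joined only through one ketone carbon. Ring A (C1 to C6) carries the carbonyl at C1, a hydroxyl at C2, chlorine at C3, methoxy groups at C4 and C6, and hydrogen at C5. Ring B (C1' to C6') carries the carbonyl at C1', a methoxy group at C2', a free hydroxyl at C4' and a methyl group at C6'.
- There is no stereocentre, so no question of neighbouring stereocentres arises; the only spatial feature is the twist of ring B out of the plane of the hydrogen-bonded ring A–carbonyl unit.
- All four positions ortho to the ketone are substituted. The carbonyl is therefore shielded, and forming either aryl–carbonyl bond by a late acylation is difficult.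
- The fragile groups are the C3–Cl bond (reductive cleavage), the methoxy groups at C6 and C2' next to the carbonyl (Lewis-acid demethylation), and both electron-rich rings (over-halogenation).
- The real difficulty is differentiation: five oxygen substituents must end up as three methyl ethers, one chelated phenol and one free phenol, and the single chlorine must sit at C3 rather than at C5 or on ring B.
- The key step uses the alternating oxygenation of ring A (oxygen at C2, C4 and C6), which is the pattern of a 1,3,5-tricarbonyl chain. C1 and C2 come from a β-keto ester already attached to ring B. C3 to C6 come from a four-carbon ketene acetal enone whose acetal carbon becomes C6 with its methoxy group in place. C2 and C4 emerge as a chelated and a free hydroxyl that can be told apart.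

## Logic of the disconnections

18 ⇒ 17. The benzylic C–O bond at O4' is cut (a protecting group is added in the reverse sense). O4' must stay masked to the end, because a free phenol on ring B would pull the chlorination onto that ring and would compete with O4 in the methylation. Nothing is gained in skeleton. The forward step must remove benzyl without touching C3–Cl or the ketone.

17 ⇒ 16. The C3–Cl bond is cut. C3 is ortho to the phenol and para to the C6 methoxy group, a natural site for an electrophile, and a late chlorination lets ring A be built from halogen-free open-chain pieces. The forward step must distinguish C3 from C5 and ring A from ring B.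

16 ⇒ 15. The O4–CH3 bond is cut. In 15 the O2 hydroxyl is locked in a hydrogen bond to the ketone while O4 is free and more acidic, so the two can be told apart without protection. This leads back to the resorcinol that an annulation gives directly. The forward step must stop at mono-methylation.

15 ⇒ 8 + 13. The C1–C6 and C2–C3 bonds of ring A are cut. This avoids making a tetra-ortho-substituted aryl–carbonyl bond, because the ketone carbon is already bonded to ring B in 8. Ring A is reduced to a four-carbon enone, and the C6 methoxy group arrives ready-made. The forward step needs carbon–carbon bond formation at the acetal carbon of 13 and then a Claisen closure on the ester rather than on the ketone.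

13 ⇒ 12. The two C–O bonds at C4 of the butenone are cut. Methoxide can replace both chlorides of a β,β-dichloro enone by addition–elimination. The forward step must avoid water, since the ketene acetal hydrolyses easily.

12 ⇒ 9 + 10. The C2–C3 bond of the butenone is cut, through the trichloro ketone 11. This is an acylation of an alkene by an acid chloride, and it reduces the enone to two bulk chemicals. The forward step needs a stoichiometric Lewis acid and loss of HCl from 11.

8 ⇒ 4 + 5. The bond between the ketone carbon and the CH2 group is cut, through 6 and 7. A malonate half ester supplies the two-carbon ester unit and loses CO2 afterwards. The acyl carbon lies between two ortho substituents, so the forward step uses the acid chloride and not a milder acyl donor. The methyl ester is kept so that methoxide is the only alkoxide present in the annulation, which makes any exchange at the ketene acetal carbon degenerate.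

4 ⇒ 3. The acyl–oxygen bond of the methyl ester is cut. The forward hydrolysis takes place at a hindered carbonyl and needs forcing hydroxide conditions that the aryl ethers tolerate.

3 ⇒ 2. The O2'–CH3 bond is cut. The forward step methylates a hydrogen-bonded phenol, which needs excess reagent and mild heat.

2 ⇒ 1. The O4'–benzyl bond is cut. In 1 the full carbon skeleton of ring B is present and its two hydroxyls are already distinguished by the hydrogen bond to the ester. Benzyl is chosen because, of the common phenol protecting groups, it is the one that should survive hydroxide, oxalyl chloride, NaH and NCS alike. The forward step must alkylate O4' only.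

## Other disconnections considered

Alternative 1: aryne acyl-alkylation.
- Cut: ring B is taken out as an aryne. The bonds cut are C1'–C(=O) and the bond from C6' to its one-carbon substituent. On the target numbering this second bond is at C6', the carbon that carries the methyl group, and not at C2', which carries the methoxy group.
- Forward step: fluoride (CsF) releases the aryne from silyl triflate A3. The carbanion of the ring A β-keto ester A2 adds to the aryne carbon remote from the methoxy group, the aryl anion closes onto the ketone, and the four-membered alkoxide fragments. The aroyl group ends at C1' and a CH2CO2Me group at C6', giving A1. No ring is closed.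
- In favour: it is convergent, it forms the congested aryl–carbonyl bond under mild conditions, and the methoxy group steers the regiochemistry. Chlorine is already present in A2, so the C3 versus C5 question never arises; on this point it is better than the chosen plan.
- Against: A1 carries CH2CO2Me where the target has CH3, so ester hydrolysis and a decarboxylation of an arylacetic acid, which is not a spontaneous process, must follow. The aryl anion has to attack a ketone flanked by two ortho substituents; if it is protonated first, plain α-arylation results. A3 needs several steps with a regiochemical problem of its own. Two benzyl ethers must be removed next to C–Cl.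
- Comparison: both plans make two carbon–carbon bonds in one flask, but step 7 also closes a ring and arrives at the correct substitution with no surplus carbon. After the key step the count is equal (three operations each); before it this alternative is longer.

Alternative 2: Diels–Alder benzannulation of ring B.
- Cut: the alkyne carbons of ynone A5 become C1' and C6', and diene A6 supplies C2' to C5'. The bonds made are therefore C1'–C2' and C5'–C6'; the C1'–C6' bond is the alkyne itself and C2'–C3' lies inside the diene.
- Forward step: (4+2) cycloaddition with the nucleophilic CH2 terminus of A6 adding to the β-carbon of the ynone, then loss of methanol and desilylation, gives A4 with the free 4'-phenol.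
- In favour: the regiochemistry follows from the polarisation of both partners. The 2'-methoxy group, the 4'-hydroxyl and the 6'-methyl group arrive in one step. Chlorine is carried in from the start. The only step left is acidic removal of the methoxymethyl group, which cannot touch C–Cl. On these three points (chlorine position, end game, no hydrogenolysis) it is better than the chosen plan. A6 would come from silylation of 13, so the two plans share that chemistry. The longest linear sequence on paper is about six steps, shorter than the chosen plan.
- Against: A6 is an extremely moisture-sensitive silyl ketene acetal diene. A5 has to be built on a fully substituted, chlorinated ring A through formylation, protection, propynyl addition and oxidation. The ynone carbonyl is twisted by two ortho substituents, which may slow the cycloaddition and let a Mukaiyama–Michael addition without ring closure intervene.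
- Comparison: this plan builds ring B on ring A, the reverse of the chosen plan, and is a serious competitor. The chosen plan has cheaper and more robust partners, but pays with a late regioselective chlorination and a hydrogenolysis.

Alternative 3: acylpyrone to ring B.
- Cut: the C2'–C3' and C4'–C5' bonds of ring B.
- Forward step: 5-aroyl-2-pyranone A8 and ketene bis(trimethylsilyl) acetal A9 undergo an inverse-electron-demand (4+2) cycloaddition. The bridged adduct loses CO2, and loss of trimethylsilanol gives A7 with the free 4'-phenol.
- In favour: loss of CO2 makes the aromatisation irreversible, the pyranone polarisation sets the regiochemistry, and chlorine is in place from the start (better than the chosen plan on that point).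
- Against: A8 is not a stock compound. A 6-methoxy-4-methyl-2-pyranone acylated at C5 by a hindered aroyl group is a synthesis problem of its own. Its 6-methoxy group also lowers the electrophilicity that the inverse-demand step needs. A9 is moisture-sensitive. The benzyl ether must still be cleaved next to C–Cl, so the final step carries the same risk as step 10 (equal on that point).
- Comparison: mechanistically it is elegant and needs no oxidation-level adjustment, as in the chosen plan. The several steps needed for A8 make it longer overall, and its precursor is less certain than 8 and 13.

Key step: step 7

Remark on the chemistry: ring A is numbered from the carbonyl-bearing carbon C1 through C2 (OH) and C3 (Cl), ring B from C1' (carbonyl) through C2' (OMe) to C6' (CH3); 13 is treated as a compound to be made.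

Step 1
Reactants: 1 methyl orsellinate (methyl 2,4-dihydroxy-6-methylbenzoate)
Product: 2 methyl 4-(benzyloxy)-2-hydroxy-6-methylbenzoate
Conditions: BnBr (1.05 equiv), K2CO3, acetone, reflux
Reagents that add atoms: benzyl bromide, BrCc1ccccc1
Why: Williamson etherification; the 4-hydroxyl is the more acidic and the only unchelated phenol (the 2-hydroxyl is hydrogen-bonded to the ester carbonyl), so one equivalent of benzyl bromide with a weak base should alkylate O4 only.

Step 2
Reactants: 2 methyl 4-(benzyloxy)-2-hydroxy-6-methylbenzoate
Product: 3 methyl 4-(benzyloxy)-2-methoxy-6-methylbenzoate
Conditions: MeI (3 equiv), K2CO3, DMF, 50 °C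
Reagents that add atoms: iodomethane, CI
Why: Williamson methylation of the remaining hydrogen-bonded phenol with excess iodomethane in a dipolar aprotic solvent; no other site of 2 is nucleophilic under carbonate.

Step 3
Reactants: 3 methyl 4-(benzyloxy)-2-methoxy-6-methylbenzoate
Product: 4 4-(benzyloxy)-2-methoxy-6-methylbenzoic acid
Conditions: KOH, DMSO–H2O (4:1), 90 °C; then 1 M HCl, 0 °C
Reagents that add atoms: potassium hydroxide, [K+].[OH-]
Why: Saponification of a di-ortho-substituted benzoate needs poorly solvated hydroxide and heat; the aryl ethers are inert, and cold acidification avoids protodecarboxylation of the electron-rich acid.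

Step 4
Reactants: 4 4-(benzyloxy)-2-methoxy-6-methylbenzoic acid; 5 potassium methyl malonate
Product: 8 methyl 3-[4-(benzyloxy)-2-methoxy-6-methylphenyl]-3-oxopropanoate, via acid chloride 6 (not isolated), via acylmalonic half ester 7 (not isolated)
Conditions: (COCl)2, cat. DMF, CH2Cl2, 0 °C to rt, evaporate; then 5, MgCl2, Et3N, MeCN, 0 °C to rt; 1 M HCl
Reagents that add atoms: oxalyl chloride, O=C(Cl)C(=O)Cl (chlorine of intermediate 6 only; no atom of it remains in 8)
Why: Acid chloride formation, C-acylation of the magnesium enolate of the malonate half ester, and decarboxylation on acidification (malonate half-ester homologation of the Masamune type in its acid chloride form); the acid chloride is used because the di-ortho-substituted acyl carbon needs a strongly activated electrophile.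

Step 5
Reactants: 9 acetyl chloride; 10 1,1-dichloroethene
Product: 12 4,4-dichlorobut-3-en-2-one, via 4,4,4-trichlorobutan-2-one 11 (not isolated)
Conditions: AlCl3 (1.1 equiv), CH2Cl2, 0 °C to rt; ice/aq. HCl; distillation with loss of HCl
Reagents that add atoms: none
Why: Friedel–Crafts-type acylation of an alkene; the acylium ion from 9 adds to the CH2 terminus of 10, chloride captures the dichlorocarbenium ion to give 11, and 11 loses HCl by β-elimination to the conjugated dichloro enone.

Step 6
Reactants: 12 4,4-dichlorobut-3-en-2-one
Product: 13 4,4-dimethoxybut-3-en-2-one
Conditions: NaOMe (2.2 equiv), MeOH, 0 °C to rt; filter, distil, store dry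
Reagents that add atoms: sodium methoxide, [Na+].[O-]C
Why: Two successive vinylic addition–elimination substitutions of chloride by methoxide at the β-carbon, each activated by conjugation to the ketone; the product is a push–pull ketene acetal that must be kept away from water.

Step 7
Reactants: 8 methyl 3-[4-(benzyloxy)-2-methoxy-6-methylphenyl]-3-oxopropanoate; 13 4,4-dimethoxybut-3-en-2-one
Product: 15 [4-(benzyloxy)-2-methoxy-6-methylphenyl](2,4-dihydroxy-6-methoxyphenyl)methanone, via vinylogous ester adduct 14 (not isolated)
Conditions: NaH (1.1 equiv), THF, 0 °C; 13 (1.2 equiv), rt to 50 °C; then NaH (2.2 equiv), reflux; 1 M HCl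
Reagents that add atoms: none
Why: NaH turns 8 into its sodium enolate, whose central carbon adds to the acetal carbon of 13 and expels methoxide; this forms the C1–C6 bond and gives adduct 14 with the C6 methoxy group in place. Further base removes the doubly activated C–H of 14 and then a proton of the methyl ketone, and the terminal enolate carbon attacks the ester carbonyl with loss of methoxide, forming the C2–C3 bond. Ring A closes in a 6-(enolendo)-exo-trig Claisen (Dieckmann-type) mode, and the resulting cyclohexadienedione tautomerises to the resorcinol without an oxidant because the chain is already at the aromatic oxidation level. The closest known reaction type is the (3+3) Michael addition–elimination and Claisen benzannulation of 1,3-dicarbonyl anions with β-alkoxy enones and α-oxo ketene acetals, for which the dithioacetals are the better-tested partners. No stereocentre is formed. The first bond can form only at C4 of 13, the one carbon that carries leaving groups. The closure must take place at the ester and not by aldol attack on the ketone or through oxygen to a 2-pyranone; the ketone is shielded by the 2'-methoxy and 6'-methyl groups of ring B, the dianion reacts through carbon, and a pyranone would be reopened by methoxide whereas the phenoxide of 15 is a thermodynamic sink.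

Step 8
Reactants: 15 [4-(benzyloxy)-2-methoxy-6-methylphenyl](2,4-dihydroxy-6-methoxyphenyl)methanone
Product: 16 [4-(benzyloxy)-2-methoxy-6-methylphenyl](2-hydroxy-4,6-dimethoxyphenyl)methanone
Conditions: MeI (1.05 equiv), K2CO3 (1.1 equiv), acetone, rt to 40 °C
Reagents that add atoms: iodomethane, CI
Why: Williamson methylation with one equivalent of reagent; O4 is free and the more acidic (para to the carbonyl), whereas O2 is held in a hydrogen bond to the ketone, so mono-methylation at O4 is expected.

Step 9
Reactants: 16 [4-(benzyloxy)-2-methoxy-6-methylphenyl](2-hydroxy-4,6-dimethoxyphenyl)methanone
Product: 17 [4-(benzyloxy)-2-methoxy-6-methylphenyl](3-chloro-2-hydroxy-4,6-dimethoxyphenyl)methanone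
Conditions: NCS (1.05 equiv), MeCN, 0 °C to rt, dark
Reagents that add atoms: N-chlorosuccinimide, O=C1CCC(=O)N1Cl
Why: Electrophilic aromatic chlorination; ring A with three oxygen donors is more nucleophilic than ring B with two ethers, and C3 (ortho to the phenol, para to the C6 methoxy group) is less crowded than C5, which lies between two methoxy groups; one equivalent at low temperature limits dichlorination.

Step 10
Reactants: 17 [4-(benzyloxy)-2-methoxy-6-methylphenyl](3-chloro-2-hydroxy-4,6-dimethoxyphenyl)methanone
Product: 18 (3-chloro-2-hydroxy-4,6-dimethoxyphenyl)(4-hydroxy-2-methoxy-6-methylphenyl)methanone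
Conditions: H2 (1 atm), 5% Pd/C, EtOAc, rt, stopped after one equivalent of H2
Reagents that add atoms: none
Why: Hydrogenolysis of a benzyl aryl ether in a neutral solvent; benzylic C–O cleavage is much faster than hydrogenolysis of an electron-rich aryl chloride, which needs base to run at a useful rate, and the hindered chelated ketone should not be reduced at 1 atm.

## Compound list

1 | methyl orsellinate (methyl 2,4-dihydroxy-6-methylbenzoate) | COC(=O)c1c(C)cc(O)cc1O | starting material
2 | methyl 4-(benzyloxy)-2-hydroxy-6-methylbenzoate | COC(=O)c1c(C)cc(OCc2ccccc2)cc1O | intermediate
3 | methyl 4-(benzyloxy)-2-methoxy-6-methylbenzoate | COC(=O)c1c(C)cc(OCc2ccccc2)cc1OC | intermediate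
4 | 4-(benzyloxy)-2-methoxy-6-methylbenzoic acid | OC(=O)c1c(C)cc(OCc2ccccc2)cc1OC | intermediate
5 | potassium methyl malonate | COC(=O)CC(=O)[O-].[K+] | starting material
6 | 4-(benzyloxy)-2-methoxy-6-methylbenzoyl chloride | ClC(=O)c1c(C)cc(OCc2ccccc2)cc1OC | intermediate (not isolated)
7 | 2-[4-(benzyloxy)-2-methoxy-6-methylbenzoyl]-3-methoxy-3-oxopropanoic acid (racemic, enolisable centre; present as its magnesium chelate) | COC(=O)C(C(O)=O)C(=O)c1c(C)cc(OCc2ccccc2)cc1OC | intermediate (not isolated)
8 | methyl 3-[4-(benzyloxy)-2-methoxy-6-methylphenyl]-3-oxopropanoate | COC(=O)CC(=O)c1c(C)cc(OCc2ccccc2)cc1OC | intermediate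
9 | acetyl chloride | CC(=O)Cl | starting material
10 | 1,1-dichloroethene | C=C(Cl)Cl | starting material
11 | 4,4,4-trichlorobutan-2-one | CC(=O)CC(Cl)(Cl)Cl | intermediate (not isolated)
12 | 4,4-dichlorobut-3-en-2-one | CC(=O)C=C(Cl)Cl | intermediate
13 | 4,4-dimethoxybut-3-en-2-one | CC(=O)C=C(OC)OC | intermediate
14 | methyl (3E)-2-[4-(benzyloxy)-2-methoxy-6-methylbenzoyl]-3-methoxy-5-oxohex-3-enoate (C2 racemic and enolisable; drawn in the alkene geometry that can cyclise) | COC(=O)C(C(=O)c1c(C)cc(OCc2ccccc2)cc1OC)/C(OC)=C\C(C)=O | intermediate (not isolated)
15 | [4-(benzyloxy)-2-methoxy-6-methylphenyl](2,4-dihydroxy-6-methoxyphenyl)methanone | COc1cc(O)cc(O)c1C(=O)c1c(C)cc(OCc2ccccc2)cc1OC | intermediate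
16 | [4-(benzyloxy)-2-methoxy-6-methylphenyl](2-hydroxy-4,6-dimethoxyphenyl)methanone | COc1cc(OC)c(C(=O)c2c(C)cc(OCc3ccccc3)cc2OC)c(O)c1 | intermediate
17 | [4-(benzyloxy)-2-methoxy-6-methylphenyl](3-chloro-2-hydroxy-4,6-dimethoxyphenyl)methanone | COc1cc(OC)c(C(=O)c2c(C)cc(OCc3ccccc3)cc2OC)c(O)c1Cl | intermediate
18 | (3-chloro-2-hydroxy-4,6-dimethoxyphenyl)(4-hydroxy-2-methoxy-6-methylphenyl)methanone | COc1cc(OC)c(C(=O)c2c(C)cc(O)cc2OC)c(O)c1Cl | target

## Step count and least certain steps

Total step count: 10. Longest linear sequence: 8 (steps 1, 2, 3, 4, 7, 8, 9, 10); steps 5 and 6 form the two-step branch to 13.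

Step 7 (key step). The conjugate addition to 13 may be slow, because its two methoxy groups make it a weak acceptor; 13 could then self-condense or hydrolyse before it is consumed. After the addition, closure through oxygen to a 2-pyranone or aldol closure onto the ketone could compete with the Claisen closure. The fallback abandons the annulation and sets out from 6 (made from 4 as in step 4). Esterification with 3,5-dimethoxyphenol (Et3N, DMAP, CH2Cl2) would give 3,5-dimethoxyphenyl 4-(benzyloxy)-2-methoxy-6-methylbenzoate F1. An ortho-Fries rearrangement (TiCl4, CH2Cl2, 0 °C to rt) would move the acyl group to the carbon between the phenol oxygen and a methoxy group. The route is rejoined at 16, so step 8 is no longer needed.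

Step 9. Chlorination at C5, on ring B, or twice is possible, because every open position of both rings is activated by two or three oxygen substituents. The fallback brings the chlorine in with ring A. Starting from 6, esterification with 2-chloro-3,5-dimethoxyphenol would give 2-chloro-3,5-dimethoxyphenyl 4-(benzyloxy)-2-methoxy-6-methylbenzoate F2. Its ortho-Fries rearrangement (TiCl4, CH2Cl2) can take place only at the single free ortho position of the phenol. The route is rejoined at 17.

Step 10. The C3–Cl bond could be lost by hydrogenolysis, or the ketone over-reduced, if the catalyst is too active or the reaction runs on after the benzyl group has gone. The fallback replaces reduction by Lewis-acid cleavage with a cation scavenger: BCl3 and pentamethylbenzene in CH2Cl2 at −78 °C, a temperature at which the methyl ethers should survive. It runs from 17 to 18 and makes no new compound (F0).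

Step 4. Acylation at the di-ortho-substituted acyl carbon may be incomplete, or the malonate enolate may be acylated on oxygen or twice. The fallback moves the bond formation to an unhindered carbon. Starting from 4, MeLi (2.2 equiv, THF, 0 °C to rt) would give 1-[4-(benzyloxy)-2-methoxy-6-methylphenyl]ethan-1-one F3. Its enolate would be carboxylated with dimethyl carbonate (NaH, THF, reflux). The route is rejoined at 8.

Step 3. Hydrolysis at the hindered ester carbonyl may stall, or the acid may lose CO2 during acidification. The fallback attacks the ester methyl carbon instead of the carbonyl: LiI in pyridine at reflux (SN2 dealkylation), then cold acidification. It runs from 3 to 4 and makes no new compound (F0).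

## Further compounds

F1 | step 7 | 3,5-dimethoxyphenyl 4-(benzyloxy)-2-methoxy-6-methylbenzoate | COc1cc(OC)cc(OC(=O)c2c(C)cc(OCc3ccccc3)cc2OC)c1
F2 | step 9 | 2-chloro-3,5-dimethoxyphenyl 4-(benzyloxy)-2-methoxy-6-methylbenzoate | COc1cc(OC)c(Cl)c(OC(=O)c2c(C)cc(OCc3ccccc3)cc2OC)c1
F0 | step 10 | none | none
F3 | step 4 | 1-[4-(benzyloxy)-2-methoxy-6-methylphenyl]ethan-1-one | CC(=O)c1c(C)cc(OCc2ccccc2)cc1OC
F0 | step 3 | none | none
A1 | alternative 1 | methyl 2-[5-(benzyloxy)-2-[2-(benzyloxy)-3-chloro-4,6-dimethoxybenzoyl]-3-methoxyphenyl]acetate | COC(=O)Cc1cc(OCc2ccccc2)cc(OC)c1C(=O)c1c(OC)cc(OC)c(Cl)c1OCc1ccccc1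
A2 | alternative 1 | methyl 3-[2-(benzyloxy)-3-chloro-4,6-dimethoxyphenyl]-3-oxopropanoate | COC(=O)CC(=O)c1c(OC)cc(OC)c(Cl)c1OCc1ccccc1
A3 | alternative 1 | 5-(benzyloxy)-3-methoxy-2-(trimethylsilyl)phenyl trifluoromethanesulfonate | COc1cc(OCc2ccccc2)cc(OS(=O)(=O)C(F)(F)F)c1[Si](C)(C)C
A4 | alternative 2 | [3-chloro-4,6-dimethoxy-2-(methoxymethoxy)phenyl](4-hydroxy-2-methoxy-6-methylphenyl)methanone | COCOc1c(Cl)c(OC)cc(OC)c1C(=O)c1c(C)cc(O)cc1OC
A5 | alternative 2 | 1-[3-chloro-4,6-dimethoxy-2-(methoxymethoxy)phenyl]but-2-yn-1-one | CC#CC(=O)c1c(OC)cc(OC)c(Cl)c1OCOC
A6 | alternative 2 | 1,1-dimethoxy-3-(trimethylsilyloxy)buta-1,3-diene | COC(OC)=CC(=C)O[Si](C)(C)C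
A7 | alternative 3 | [2-(benzyloxy)-3-chloro-4,6-dimethoxyphenyl](4-hydroxy-2-methoxy-6-methylphenyl)methanone | COc1cc(OC)c(C(=O)c2c(C)cc(O)cc2OC)c(OCc2ccccc2)c1Cl
A8 | alternative 3 | 5-[2-(benzyloxy)-3-chloro-4,6-dimethoxybenzoyl]-6-methoxy-4-methyl-2H-pyran-2-one | COc1oc(=O)cc(C)c1C(=O)c1c(OC)cc(OC)c(Cl)c1OCc1ccccc1
A9 | alternative 3 | 1,1-bis(trimethylsilyloxy)ethene | C=C(O[Si](C)(C)C)O[Si](C)(C)C
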